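30.8 % of the reagent charged ends as target in the autumn and dawn runs. Call this the reagent's share: target formed per reagent charged. It is the number you need for the new flask, in which solid substrate dissolves to starting material and target forms.

| flask | solid substrate | reagent | second substrate | catalyst | remark | time |
|---|---|---|---|---|---|---|
| autumn | 0.044 M | 0.066 M | 0.066 M (in portions, 4) | 0.66 mM | run made earlier; portions every 1.5 h |  |
| dawn | 0.099 M | 0.066 M | 0.066 M (in portions, 4) | 0.66 mM | run made earlier; portions every 1.5 h |  |
| midnight | 0.066 M | 0.033 M | 0.066 M (in portions, 4) | 0.66 mM | run made earlier; portions every 1.5 h |  |
| flask | 0.066 M | 0.0660 M | 0.0660 M (in portions, 4) | 0.66 mM | the portions of second substrate follow each other after 1.5 h, the first at the start | 15 d |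

- autumn (time / d: target / %, starting material / %, solid substrate / %): 1.67: 46.6, 53.5, 0.6; 4.00: 45.8, 56.5, 0; 8.00: 47.4, 51.9, 0; 12.0: 46.2, 53.3, 0
- dawn (time / d: target / %, starting material / %, solid substrate / %): 1.04: 19.9, 60.7, 19.7; 2.00: 21.1, 61.0, 17.8; 5.00: 21.0, 60.2, 16.7; 12.0: 19.8, 60.1, 18.8
- midnight (time / d: target / %, starting material / %, solid substrate / %): 1.04: 16.8, 81.3, 0; 2.00: 16.8, 82.3, 0; 5.00: 17.7, 82.9, 0.1; 12.0: 18.8, 82.8, 0.1

(standard deviation of a reading: 1 percentage point)

- solid substrate is a solid; its amount is given per volume of the solution
- at the start none of the solid substrate is in solution
- what has only dissolved of solid substrate counts as not reacted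
- the reaction counts as stopped when no species that holds the solid substrate changes by six tenths of a point or more over the second half of the time
- starting material means what is dissolved; the solid is not counted in it

* why nothing more happens at 15 d, or that something still does (for what has run out or reacted, a solid counts together with what of it has only dissolved) (all of the solid substrate has reacted / the reagent has run out first / it is still moving / no working catalyst is left)
* how much target there is at 15 d, in percent of the solid substrate charged
* how much starting material there is at 15 d, in percent of the solid substrate charged

The target readings of autumn and dawn are flat within scatter, so you may replace each of these two curves by its mean, which is good to 0.5 percentage points. The shares are 31.0 % in autumn and 30.7 % in dawn, a difference of 0.30 points, although the solid charged goes from 0.044 M to 0.099 M. In the midnight run the reagent charge is cut to 50.0 % of that charge and the target to 56.8 % of what autumn and dawn give. Target follows the reagent, though not in proportion, so I call the reagent the limiting reagent, and I carry the share for this reagent, second substrate and catalyst charge.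

Two extreme versions of the flask can be done in the head. Suppose solid stayed in excess, as in dawn. Then [starting material] would sit at the dawn reading of 0.0599 M beside [target] of 0.0204 M, which takes 0.0802 M of solid, more than the 0.066 M charged. So the flask stands at the other extreme, that of autumn, with the solid dissolved: target 30.8 %, and starting material the rest, 69.2 %.

The forecast gives 31 % target and 69 % starting material, but for the end it says no working catalyst is left: “the catalyst dies after about 30 turnovers”. There I differ from it, since I expect the reagent to run out first.

The flask gives this end: the reagent has run out first, with 31.2 % target and 68.8 % starting material.

    starting material + reagent + catalyst → catalyst + target (k = 32000 M⁻² h⁻¹)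
    second substrate + reagent + catalyst → catalyst + second product (k = 33000 M⁻² h⁻¹)
    2 reagent → homo dimer (k = 2.00 M⁻¹ h⁻¹)
    solid substrate ⇌ starting material, rate k4*(cs4 - [starting material]) while solid is left; crystals form when [starting material] > cs4 (solubility = 0.0600 M, k = 0.210 h⁻¹)

In the flask at 15.0 d, reagent stands at 0 % of its charge and catalyst at 100 %. The share read from this flask is 31.2 %. Now take the neighbouring flask with 0.17 M of solid substrate and the other charges as before: the share carried over gives 12.0 % target, and that flask holds 12.1 %.

Readings and results come from a simulation with made-up constants; scatter was added.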